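The data were generated by integration for substances that don't exist; the scatter is artificial.

The target does not stay as it is: in the blue run the isomer of the product climbs behind it, so the next run has to be chosen by how long target is left lying in the warm flask.

| setting | blue | violet | gamma | delta | eta | zeta |
|---|---|---|---|---|---|---|
| substrate | 0.10 M | 0.050 M | 0.10 M | 0.10 M | 0.10 M | 0.10 M (fed, over 25 h) |
| partner | 0.20 M | 0.20 M | 0.200 M | 0.200 M (fed, over 25 h) | 0.200 M (in portions, 4, over 25 h) | 0.200 M |
| free catalyst | 0.10 mM | 0.10 mM | 0.10 mM | 0.10 mM | 0.10 mM | 0.10 mM |
| temperature | −20 °C | −20 °C | −20 °C |  | −20 °C | −20 °C |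
| remark | run made earlier | run made earlier | everything together at the start | the addition at −60 °C, then warmed to −20 °C; the feed brings no volume worth counting | first portion at the start, last at 25 h | all else is in the flask from the start; the feed brings no volume worth counting |
| time |  |  | 30 h | 30 h | 30 h | 30 h |

| run | time / h | target / % | isomer of the product / % |
|---|---|---|---|
| blue | 1.50 | 3.2 | 0.8 |
| blue | 5.00 | 10.8 | 1.4 |
| blue | 8.00 | 15.6 | 2.1 |
| blue | 12.0 | 23.2 | 4.1 |
| blue | 20.0 | 32.7 | 9.7 |
| violet | 1.33 | 5.5 | 0 |
| violet | 2.50 | 10.2 | 0 |
| violet | 4.00 | 14.5 | 1.4 |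
| violet | 5.00 | 20.2 | 1.4 |
| violet | 6.00 | 22.4 | 1.9 |

(readings scatter by 0.5 percentage points)

- the numbers in the tables scatter by 0.5 percentage points (one standard deviation)
- the earlier runs do not show what temperature does; that part of a forecast is a guess

- the flask that comes out highest in share of target in target plus isomer of the product, or "all alike" when all lie within 1.5 percentage points (gamma / delta / eta / zeta / all alike)
- share of target in target plus isomer of the product at the end, gamma
- share of target in target plus isomer of the product at the end, delta
- share of target in target plus isomer of the product at the end, eta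
- share of target in target plus isomer of the product at the end, zeta

Target and isomer together arrive at 0.00212 M/h in the blue run and at 0.00202 M/h in the violet run, which has half the substrate. So the rate of making, r, hardly follows c(substrate): it is near zero order. Take the isomer as formed first order from target, with rate k·c(target). Dividing the last blue isomer reading by the area under the blue target curve gives this loss constant k, 0.0264 /h.

Integrating with steady r over a warm time τ gives c(target) = (r/k)(1 − e^(−kτ)), while target plus isomer is rτ. The share of target (the selectivity) is therefore S = (1 − e^(−kτ))/(kτ), and r cancels.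

My own reckoning for gamma, with τ = 30 h, is S = 69.1 %. Zeta's feed of 0.00400 M/h is faster than the making, but c(substrate) starts from zero in zeta, so a steady r cannot be assumed there and zeta gets no figure. For delta, guessing that nothing forms in the cold leaves τ = 5.00 h, so S = 93.7 %, above gamma. Eta falls between them, with no figure, since partner stood at 0.20 M in both runs. The decision is to charge as in delta if share counts, at a price of about 9.93 % target.

The forecast names delta: gamma 68 % (64 % to 72 %), delta 92 % (84 % to 97 %), eta 76 % (70 % to 82 %), zeta 69 % (64 % to 74 %). On delta it stands below my figure, and it adds: “The temperature effect is a guess.”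

Delta comes out highest at 92.3 %, with gamma at 68.7 %, eta at 73.9 % and zeta at 72.1 %.

    substrate + free catalyst → catalyst intermediate A (k = 0.499 /M/s, Ea = 48.0 kJ/mol)
    partner + catalyst intermediate A → catalyst intermediate B (k = 0.0563 /M/s, Ea = 39.0 kJ/mol)
    catalyst intermediate B ⇌ released group + catalyst intermediate C (K = 0.100 M, k = 0.0969 /s, Ea = 68.0 kJ/mol, ΔH = −38.0 kJ/mol)
    catalyst intermediate C → free catalyst + target (k = 0.0443 /s, Ea = 66.0 kJ/mol)
    partner → decomposed reagent (k = 1.09 × 10⁻⁶ /s, Ea = 96.0 kJ/mol)
    target ⇌ isomer of the product (K = 1.30, k = 8.98 × 10⁻⁶ /s, Ea = 94.0 kJ/mol, ΔH = −3.00 kJ/mol)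
    released group → by-product carried off (k = 1.37 × 10⁻⁵ /s, Ea = 75.0 kJ/mol)
    (constants at −20 °C)

At 30.0 h delta holds 11.5 % target with 87.4 % substrate still there, less target than gamma's 41.1 %. The forecast would turn wrong with a late reading: at 300 h delta stands at 43.5 % and gamma at 43.5 %. Gamma read at 5.0 d gives S = 30.3 % with the same k, while that flask stands higher, at 44.1 %.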